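**Retrosynthetic overview**
1. Rings and numbering (clerodane type, α = face of the C-20 methyl): ring A = cyclohexene C-1–C-5/C-10 (2-OH); ring B = cyclohexane C-5–C-10 (7-OAc, 8- and 9-methyl); ring C = cycloheptanone (C-1, C-10, C-9, C-11, C-12, C-13, C-16); ring D = lactone (C-4, C-5, C-19, O, C-18); ring E = furan.
2. Endgame: the 2α-OH comes from Luche reduction of a 2-oxo-Δ3 enone; ring A comes from a Robinson-type aldol condensation of a C-1 acetyl group onto the non-enolisable C-4 ketone of an α-keto spiro-lactone.
3. Key disconnection: ring D and the quaternary C-5 arise by a one-pot carboxylate SN2/intramolecular Michael [3+2] annulation of 1,3-dithiane-2-carboxylic acid (C-18 plus masked C-4 ketone) with a ring B 19-chloro-Δ5-7-ketone. It is possible because the acetoxy carbon C-7 of ring B lies 1,3 to C-5 (the atom shared by rings A, B and D) and C-19 hangs on C-5: at the 7-ketone level C-5 is an enone β-carbon and C-19 its allylic CH2Cl.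
4. The chloro enone comes by 1,3-carbonyl transposition (Saegusa–Ito, ClCH2Li, Dauben–Babler) from the C-5 ketone of a B/C/E tricycle. That tricycle is made by a [4+3] Mukaiyama–Michael/aldol annulation of (R)-3,4-dimethylcyclohex-2-enone with a 3-acetyl-2-formylfuran equivalent, then vinyl cuprate addition at C-1.
5. Order of ring formation: B (organocatalytic Michael/aldol) → C (fused onto the purchased furan E) → D (key step) → A.

Key step: step 13

**Route**

Step 1
Reactants: 1 propanal; 2 but-3-en-2-one
Product: 3 (R)-2-methyl-5-oxohexanal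
Conditions: (S)-α,α-diphenylprolinol trimethylsilyl ether (5 mol %), catechol (20 mol %), neat, 4 °C
Reagents that add atoms: none
Why: Enamine-catalysed asymmetric Michael addition of an aldehyde to a vinyl ketone: the E-enamine of propanal should be attacked anti to the CPh2OSiMe3 group of the (S)-catalyst, which is expected to give the (R)-configured α-methyl centre (the later C-8), and the mild conditions should suppress self-aldol reaction.

Step 2
Reactants: 3 (R)-2-methyl-5-oxohexanal
Product: 4 (R)-4-methylcyclohex-2-en-1-one
Conditions: LiOH·H2O (0.2 equiv), iPrOH, rt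
Reagents that add atoms: none
Why: Base-mediated intramolecular aldol condensation (6-enolendo-exo-trig, the ring-closing half of a Robinson annulation) of the methyl ketone onto the aldehyde forms ring B; the stereocentre ends up γ to the carbonyl and should survive the mild conditions.

Step 3
Reactants: 4 (R)-4-methylcyclohex-2-en-1-one
Product: 6 (R)-3,4-dimethylcyclohex-2-en-1-one, via silyl enol ether 5 (not isolated)
Conditions: Me2CuLi (from MeLi and CuI), Me3SiCl, Et2O, −78 °C; then Pd(OAc)2 (1.05 equiv), MeCN, rt
Reagents that add atoms: methyllithium, [Li]C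
Why: Gilman-cuprate conjugate addition with silyl trapping followed by Saegusa–Ito dehydrogenation re-forms the enone with the new methyl on the β-carbon; the transient stereocentre of the cuprate step is erased, so only the (R)-centre from step 1 remains.

Step 4
Reactants: 7 3-bromofuran-2-carbaldehyde
Product: 8 2-(3-bromofuran-2-yl)-1,3-dithiolane
Conditions: HSCH2CH2SH, BF3·OEt2 (cat.), CH2Cl2, 0 °C
Reagents that add atoms: ethane-1,2-dithiol, SCCS
Why: BF3-catalysed dithioacetalisation masks the aldehyde as a group that tolerates the palladium coupling and the TiCl4-mediated Michael addition to come.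

Step 5
Reactants: 8 2-(3-bromofuran-2-yl)-1,3-dithiolane
Product: 10 1-[2-(1,3-dithiolan-2-yl)furan-3-yl]ethan-1-one, via enol ether 9 (not isolated)
Conditions: Bu3SnC(OEt)=CH2, PdCl2(PPh3)2 (5 mol %), PhMe, 100 °C; then 1 M HCl, THF, rt
Reagents that add atoms: tributyl(1-ethoxyethenyl)stannane, CCCC[Sn](CCCC)(CCCC)C(=C)OCC; water, O
Why: Stille coupling with an α-ethoxyvinyl stannane (acetyl-anion equivalent) and mild acid hydrolysis of the enol ether, which the dithiolane should survive, install the acetyl group that will supply C-11 and C-12.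

Step 6
Reactants: 10 1-[2-(1,3-dithiolan-2-yl)furan-3-yl]ethan-1-one
Product: 11 ({1-[2-(1,3-dithiolan-2-yl)furan-3-yl]ethenyl}oxy)trimethylsilane
Conditions: Me3SiOTf, Et3N, CH2Cl2, 0 °C
Reagents that add atoms: trimethylsilyl trifluoromethanesulfonate, C[Si](C)(C)OS(=O)(=O)C(F)(F)F
Why: Soft enolisation/O-silylation of the methyl ketone gives the only possible silyl enol ether, the C-11 nucleophile.

Step 7
Reactants: 6 (R)-3,4-dimethylcyclohex-2-en-1-one; 11 ({1-[2-(1,3-dithiolan-2-yl)furan-3-yl]ethenyl}oxy)trimethylsilane
Product: 12 (3S,4R)-3-{2-[2-(1,3-dithiolan-2-yl)furan-3-yl]-2-oxoethyl}-3,4-dimethylcyclohexan-1-one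
Conditions: TiCl4 (1.1 equiv), CH2Cl2, −78 °C; aq. NaHCO3
Reagents that add atoms: none
Why: Mukaiyama–Michael addition to the TiCl4-activated enone builds the C-9 quaternary carbon; attack anti to the adjacent C-8 methyl (as in cuprate and allylsilane additions to this enone) should place the two methyls cis and the acylmethyl arm trans to the C-8 methyl.

Step 8
Reactants: 12 (3S,4R)-3-{2-[2-(1,3-dithiolan-2-yl)furan-3-yl]-2-oxoethyl}-3,4-dimethylcyclohexan-1-one
Product: 14 B/C/E tricyclic 5,12-diketone with a C-1=C-10 double bond, via keto aldehyde 13 (not isolated)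
Conditions: MeI, CaCO3, MeCN/H2O (4:1), 45 °C; then TsOH·H2O (10 mol %), PhH, 80 °C (Dean–Stark)
Reagents that add atoms: none
Why: S-Methylation/hydrolysis frees the furan aldehyde and acid-catalysed intramolecular aldol condensation (7-enolexo-exo-trig) closes ring C between C-10 and C-1; of the possible aldol adducts only this one can dehydrate to a conjugated enone, so the reversible alternatives (from C-6 or C-11) should drain into 14.

Step 9
Reactants: 14 B/C/E tricyclic 5,12-diketone with a C-1=C-10 double bond
Product: 15 1-vinyl B/C/E tricyclic 5,12-diketone (H-1 α; H-10 β; trans B/C fusion)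
Conditions: (CH2=CH)2CuMgBr (from CH2=CHMgBr 2.4 equiv and CuBr·SMe2 1.2 equiv), THF, −78 → −40 °C; sat. aq. NH4Cl
Reagents that add atoms: vinylmagnesium bromide, C=C[Mg]Br
Why: Cuprate conjugate addition to the β-furyl enone puts the vinyl group (future C-2 and C-3) on C-1 from the face opposite the pseudo-axial C-20 methyl, and protonation of the C-10 enolate anti to the same methyl should give the trans B/C fusion, which is also the expected stable epimer of this enolisable centre.

Step 10
Reactants: 15 1-vinyl B/C/E tricyclic 5,12-diketone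
Product: 17 1-vinyl Δ6-5-ketone (ring B enone; 12-ketone kept), via bis-silyl enol ether 16 (not isolated)
Conditions: LiN(iPr)2 (2.4 equiv), Me3SiCl, THF, −78 °C; then Pd(OAc)2 (1.2 equiv), MeCN, rt; 1 M HCl work-up
Reagents that add atoms: none
Why: Kinetic bis-enolisation/silylation and Saegusa–Ito oxidation: deprotonation in ring B occurs at the C-6 methylene and not at the hindered C-10 methine, only that enol ether has a β-hydrogen for palladium hydride elimination, and the C-11/C-12 enol ether is hydrolysed back to the ketone on work-up.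

Step 11
Reactants: 17 1-vinyl Δ6-5-ketone
Product: 18 19-chloro-5-hydroxy-Δ6 tertiary allylic alcohol (either C-5 epimer)
Conditions: LiN(SiMe3)2 (1.05 equiv), THF, −78 °C; then ICH2Cl (3 equiv), MeLi·LiBr (3 equiv), −78 °C; AcOH quench at −78 °C
Reagents that add atoms: chloroiodomethane, ClCI
Why: 1,2-Addition of chloromethyllithium (generated by I/Li exchange in the presence of the substrate, Barbier mode) to the enone carbonyl delivers C-19 with its leaving group, the more acidic furyl ketone being masked in situ as its lithium enolate; the new carbinol centre is inconsequential because C-5 becomes sp2 in the next step.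

Step 12
Reactants: 18 19-chloro-5-hydroxy-Δ6 tertiary allylic alcohol
Product: 19 19-chloro-Δ5-7-ketone (3-chloromethyl enone; 12-ketone and 1-vinyl kept)
Conditions: C5H5NH[CrO3Cl] (3 equiv), 4 Å molecular sieves, CH2Cl2, rt
Reagents that add atoms: none
Why: Dauben–Babler oxidative 1,3-transposition ([3,3] shift of the allylic chromate ester, then oxidation) moves the oxygen to C-7 and leaves the chloromethyl group on the β-carbon of the new enone; the C-8 methyl, now α to the ketone, is already in its more stable equatorial orientation.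

Step 13
Reactants: 19 19-chloro-Δ5-7-ketone; 20 1,3-dithiane-2-carboxylic acid
Product: 22 spiro-lactone 7-ketone (ring D closed; C-4 as spiro 1,3-dithiane; C-19 α), via allylic ester 21 (not isolated)
Conditions: Cs2CO3 (1.3 equiv), NaI (10 mol %), DMF, 0 °C → rt; then KOtBu (0.2 equiv), −20 → 0 °C; AcOH
Reagents that add atoms: none
Why: Proposed new method: the caesium carboxylate of 20 displaces the primary allylic chloride of the γ-chloro enone (SN2, O–C-19 bond) to give ester 21, whose dithiane C–H, now flanked by an ester and two sulfur atoms, is deprotonated so that the tertiary carbanion adds to the enone β-carbon (C-4–C-5 bond) and the resulting C-7 enolate is protonated at C-6. The closest known reactions are tandem SN2–Michael ring closures of halo-substituted Michael acceptors and conjugate additions of 2-alkoxycarbonyl-1,3-dithiane anions (glyoxylate acyl-anion equivalents) to enones; new is their union in one pot as a formal [3+2] lactone annulation that forges a spiro quaternary carbon. Ring D closes in the second event by a 5-exo-trig Michael addition, the first bond being intermolecular. The only new stereocentre, C-5, is set by the axial C-20 methyl, which lies 1,3 to C-5 and shields the α-face, so the bulky dithiane carbon should enter from the β-face (syn to H-10) and leave the CH2O arm axial and α; because the addition is reversible, the same isomer, with the smaller CH2O group rather than the quaternary dithiane carbon in the 1,3-diaxial position, is also the thermodynamic one. The step needs O-alkylation before any C-alkylation, SN2 rather than SN2′ attack and closure onto C-5 only: under carbonate the carboxylate is the sole nucleophile (the dithiane C–H becomes acidic enough only in the ester and then reacts intramolecularly), the CH2Cl terminus is primary and substitution there keeps the enone conjugated, a five-membered ring can form only at C-5, and the C-8 methyl next to the ketone can at most equilibrate to its equatorial, desired orientation.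

Step 14
Reactants: 22 spiro-lactone 7-ketone
Product: 23 spiro-lactone 7α-alcohol
Conditions: NaBH4, MeOH/THF (1:1), −30 °C
Reagents that add atoms: none
Why: Borohydride reduction of the ring B ketone: the axial C-19 and C-20 groups (both 1,3 to C-7) block the α-face, so hydride should arrive equatorially from the β-face and give the axial 7α-alcohol, while the furyl ketone (a neopentyl-flanked vinylogous ester) and the lactone should not react at low temperature.

Step 15
Reactants: 23 spiro-lactone 7α-alcohol
Product: 24 spiro-lactone 7α-acetate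
Conditions: Ac2O, 4-(dimethylamino)pyridine (0.2 equiv), pyridine, CH2Cl2, rt
Reagents that add atoms: acetic anhydride, CC(=O)OC(C)=O
Why: Nucleophile-catalysed acylation of the hindered axial alcohol installs the acetate before any other hydroxyl group exists, so no differentiation problem arises later.

Step 16
Reactants: 24 spiro-lactone 7α-acetate
Product: 25 4-oxo lactone (α-keto-γ-lactone) 7α-acetate with 1-vinyl
Conditions: PhI(OCOCF3)2 (1.5 equiv), MeCN/H2O (9:1), 0 °C → rt
Reagents that add atoms: water, O
Why: Oxidative dethioacetalisation with the hypervalent iodine reagent in wet acetonitrile unmasks the C-4 ketone; the resulting α-keto lactone has no α-hydrogen and cannot enolise, and the alkene, acetate and acyl-deactivated furan should be tolerated.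

Step 17
Reactants: 25 4-oxo lactone 7α-acetate with 1-vinyl
Product: 27 2-oxo-Δ3 pentacycle (2-dehydro target), via methyl ketone 26 (not isolated)
Conditions: PdCl2 (10 mol %), CuCl (0.3 equiv), O2 (1 atm), DMF/H2O (7:1), rt; then TsOH·H2O (10 mol %), PhH, 80 °C (Dean–Stark)
Reagents that add atoms: water, O
Why: Tsuji–Wacker oxidation converts the vinyl group into the C-2 methyl ketone (Markovnikov), and acid-catalysed Robinson-type aldol condensation (6-enolendo-exo-trig) of its methyl group onto the non-enolisable, highly electrophilic C-4 ketone closes ring A; C-1, now α to a ketone, can equilibrate to the trans A/C-fused arrangement with both ring bonds equatorial.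

Step 18
Reactants: 27 2-oxo-Δ3 pentacycle
Product: 28 CNP0182929.1 (target)
Conditions: NaBH4, CeCl3·7H2O, MeOH, −78 °C
Reagents that add atoms: none
Why: Luche reduction (1,2-selective) of the ring A enone: axial hydride delivery from the β-face should give the equatorial 2α-alcohol trans to the C-1–furan bond, and the furyl ketone, lactone and acetate are expected to be untouched at −78 °C.

**Compound list**
1 | propanal | CCC=O | starting material
2 | but-3-en-2-one (methyl vinyl ketone) | CC(=O)C=C | starting material
3 | (R)-2-methyl-5-oxohexanal | O=C[C@H](C)CCC(C)=O | intermediate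
4 | (R)-4-methylcyclohex-2-en-1-one | O=C1C=C[C@H](C)CC1 | intermediate
5 | trimethyl{[(3S,4R)-3,4-dimethylcyclohex-1-en-1-yl]oxy}silane (trans-dimethyl) | C[Si](C)(C)OC1=C[C@@H](C)[C@H](C)CC1 | intermediate (not isolated)
6 | (R)-3,4-dimethylcyclohex-2-en-1-one | O=C1C=C(C)[C@H](C)CC1 | intermediate
7 | 3-bromofuran-2-carbaldehyde | O=Cc1occc1Br | starting material
8 | 2-(3-bromofuran-2-yl)-1,3-dithiolane | Brc1ccoc1C1SCCS1 | intermediate
9 | 2-[3-(1-ethoxyethenyl)furan-2-yl]-1,3-dithiolane | CCOC(=C)c1ccoc1C1SCCS1 | intermediate (not isolated)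
10 | 1-[2-(1,3-dithiolan-2-yl)furan-3-yl]ethan-1-one | CC(=O)c1ccoc1C1SCCS1 | intermediate
11 | ({1-[2-(1,3-dithiolan-2-yl)furan-3-yl]ethenyl}oxy)trimethylsilane | C=C(O[Si](C)(C)C)c1ccoc1C1SCCS1 | intermediate
12 | (3S,4R)-3-{2-[2-(1,3-dithiolan-2-yl)furan-3-yl]-2-oxoethyl}-3,4-dimethylcyclohexan-1-one | O=C1CC[C@@H](C)[C@](C)(CC(=O)c2ccoc2C2SCCS2)C1 | intermediate
13 | 3-{2-[(1S,2R)-1,2-dimethyl-5-oxocyclohexyl]acetyl}furan-2-carbaldehyde | O=C1CC[C@@H](C)[C@](C)(CC(=O)c2ccoc2C=O)C1 | intermediate (not isolated)
14 | B/C/E tricyclic 5,12-diketone with C-1=C-10 double bond (8α,9α-dimethyl) | O=C1CC[C@@H](C)[C@]2(C)CC(=O)c3ccoc3C=C12 | intermediate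
15 | 1-vinyl B/C/E tricyclic 5,12-diketone (H-1 α, H-10 β, trans B/C fusion) | O=C1CC[C@@H](C)[C@]2(C)CC(=O)c3ccoc3[C@H](C=C)[C@@H]12 | intermediate
16 | bis(trimethylsilyl) enol ether of 15 (C-5=C-6 and C-11=C-12) | C[Si](C)(C)OC1=CC[C@@H](C)[C@]2(C)C=C(O[Si](C)(C)C)c3ccoc3[C@H](C=C)[C@@H]12 | intermediate (not isolated)
17 | 1-vinyl Δ6-5-ketone (ring B enone), 12-ketone | O=C1C=C[C@@H](C)[C@]2(C)CC(=O)c3ccoc3[C@H](C=C)[C@@H]12 | intermediate
18 | 19-chloro-5-hydroxy-Δ6 tertiary allylic alcohol (C-5 configuration left open) | OC1(CCl)C=C[C@@H](C)[C@]2(C)CC(=O)c3ccoc3[C@H](C=C)[C@@H]12 | intermediate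
19 | 19-chloro-Δ5-7-ketone (3-chloromethyl enone), 12-ketone, 1-vinyl | O=C1C=C(CCl)[C@@H]2[C@@H](C=C)c3occc3C(=O)C[C@@]2(C)[C@@H]1C | intermediate
20 | 1,3-dithiane-2-carboxylic acid | OC(=O)C1SCCCS1 | starting material
21 | C-19 1,3-dithiane-2-carboxylate ester of the Δ5-7-ketone | O=C1C=C(COC(=O)C3SCCCS3)[C@@H]2[C@@H](C=C)c3occc3C(=O)C[C@@]2(C)[C@@H]1C | intermediate (not isolated)
22 | spiro-lactone 7-ketone (C-4 as spiro 1,3-dithiane, C-19 α, C-5 quaternary) | O=C1C[C@]2(COC(=O)C23SCCCS3)[C@@H]4[C@@H](C=C)c5occc5C(=O)C[C@@]4(C)[C@@H]1C | intermediate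
23 | spiro-lactone 7α-alcohol | O[C@@H]1C[C@]2(COC(=O)C23SCCCS3)[C@@H]4[C@@H](C=C)c5occc5C(=O)C[C@@]4(C)[C@@H]1C | intermediate
24 | spiro-lactone 7α-acetate | CC(=O)O[C@@H]1C[C@]2(COC(=O)C23SCCCS3)[C@@H]4[C@@H](C=C)c5occc5C(=O)C[C@@]4(C)[C@@H]1C | intermediate
25 | 4-oxo lactone 7α-acetate with 1-vinyl | CC(=O)O[C@@H]1C[C@]2(COC(=O)C2=O)[C@@H]3[C@@H](C=C)c4occc4C(=O)C[C@@]3(C)[C@@H]1C | intermediate
26 | 1-acetyl 4-oxo lactone 7α-acetate (C-2 ketone, C-3 methyl) | CC(=O)O[C@@H]1C[C@]2(COC(=O)C2=O)[C@@H]3[C@@H](C(C)=O)c4occc4C(=O)C[C@@]3(C)[C@@H]1C | intermediate (not isolated)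
27 | 2-oxo-Δ3 pentacycle (2-dehydro target) | CC(=O)O[C@@H]1C[C@@]23COC(=O)C2=CC(=O)[C@H]2c4occc4C(=O)C[C@@](C)([C@@H]1C)[C@@H]23 | intermediate
28 | CNP0182929.1 (7α-acetoxy-2α-hydroxy-12-oxo 18,19-olide with C-1–C-16 bond) | CC(=O)O[C@@H]1C[C@@]23COC(=O)C2=C[C@H](O)[C@H]2c4occc4C(=O)C[C@@](C)([C@@H]1C)[C@@H]23 | target

**Step count**
Total: 18 steps. Longest linear sequence: 15 steps (steps 1–3 and 7–18); the furan building block takes steps 4–6.

**Steps most likely to fail**

1. Step 13 (carries the new-method label). The ring closure may stall or revert: the tertiary dithianyl carbanion must bond to a fully substituted enone carbon next to an axial methyl, so simple ester formation without cyclisation, or retro-Michael cleavage, may prevail. Fallback (known chemistry, sets out from 19 and returns at 25): the C-4 donor is changed to a secondary phosphonate carbanion and the two bond formations are run separately. Alkylation of 19 with caesium (diethoxyphosphoryl)acetate (DMF, rt) should give the allylic phosphonoacetate F1. LiCl/DBU in MeCN should close it by intramolecular Michael addition to the α-phosphono spiro-lactone 7-ketone F2. NaBH4 and then Ac2O/4-(dimethylamino)pyridine should give the 7α-alcohol F3 and its 7α-acetate F4. Deprotonation of F4 with KN(SiMe3)2 and oxygenation with O2 (oxidative dephosphonylation of the phosphonate carbanion) should deliver the 4-oxo lactone 25.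

2. Step 7. Conjugate addition may not take place: the weakly nucleophilic aryl ketone enol ether may fail to attack the β,β-disubstituted enone flanked by the C-8 methyl, leading to desilylation or 1,2-attack instead. Fallback (sets out from 6 and 8, returns at 12): the C-9–C-11 bond is made with a much stronger π-nucleophile and the furan is attached afterwards by cross-coupling. TiCl4-mediated Mukaiyama–Michael addition of 1-(ethylsulfanyl)-1-(trimethylsilyloxy)ethene to 6 should give S-ethyl 2-[(1S,2R)-1,2-dimethyl-5-oxocyclohexyl]ethanethioate F5. Bromide 8 is converted with iPrMgCl·LiCl and then ZnCl2 into [2-(1,3-dithiolan-2-yl)furan-3-yl]zinc chloride F6. Fukuyama coupling of F5 with F6 (PdCl2(PPh3)2, THF, rt) should give 12, the ring ketone being inert to the organozinc.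

3. Step 11. Chemoselectivity of the carbenoid addition may be lost: attack on an incompletely masked furyl ketone, enolisation of the hindered enone, or collapse of the chlorohydrin alkoxide to the spiro-epoxide before the quench. Fallback (sets out from 17, returns at 19, bypassing steps 11 and 12): oxygen is brought to C-7 by an enone-specific epoxidation and C-19 by olefination. Weitz–Scheffer epoxidation (H2O2, NaOH, MeOH) should give the 6,7-epoxy 5-ketone F7, either epoxide face serving. Wittig methylenation (Ph3P=CH2) of the activated, non-conjugated C-5 ketone should give the vinyl epoxide F8. Conjugate (SN2′) opening at the unhindered methylene terminus with chloride (LiCl, AcOH, THF) should give the 19-chloro-Δ5-7-alcohol F9. Dess–Martin oxidation then gives 19.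

**Further compounds**
F1 | step 13 | C-19 (diethoxyphosphoryl)acetate ester of the Δ5-7-ketone | O=C1C=C(COC(=O)CP(=O)(OCC)OCC)[C@@H]2[C@@H](C=C)c3occc3C(=O)C[C@@]2(C)[C@@H]1C
F2 | step 13 | α-(diethoxyphosphoryl) spiro-lactone 7-ketone (C-4 configuration open) | O=C1C[C@]2(COC(=O)C2P(=O)(OCC)OCC)[C@@H]3[C@@H](C=C)c4occc4C(=O)C[C@@]3(C)[C@@H]1C
F3 | step 13 | α-(diethoxyphosphoryl) spiro-lactone 7α-alcohol | O[C@@H]1C[C@]2(COC(=O)C2P(=O)(OCC)OCC)[C@@H]3[C@@H](C=C)c4occc4C(=O)C[C@@]3(C)[C@@H]1C
F4 | step 13 | α-(diethoxyphosphoryl) spiro-lactone 7α-acetate | CC(=O)O[C@@H]1C[C@]2(COC(=O)C2P(=O)(OCC)OCC)[C@@H]3[C@@H](C=C)c4occc4C(=O)C[C@@]3(C)[C@@H]1C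
F5 | step 7 | S-ethyl 2-[(1S,2R)-1,2-dimethyl-5-oxocyclohexyl]ethanethioate | O=C1CC[C@@H](C)[C@](C)(CC(=O)SCC)C1
F6 | step 7 | [2-(1,3-dithiolan-2-yl)furan-3-yl]zinc chloride | Cl[Zn]c1ccoc1C1SCCS1
F7 | step 11 | 6,7-epoxy 5-ketone (epoxide configuration open) | O=C1C2OC2[C@@H](C)[C@]3(C)CC(=O)c4ccoc4[C@H](C=C)[C@@H]13
F8 | step 11 | 6,7-epoxy 5(19)-ene (vinyl epoxide) | C=C1C2OC2[C@@H](C)[C@]3(C)CC(=O)c4ccoc4[C@H](C=C)[C@@H]13
F9 | step 11 | 19-chloro-Δ5-7-alcohol (C-7 configuration open) | OC1C=C(CCl)[C@@H]2[C@@H](C=C)c3occc3C(=O)C[C@@]2(C)[C@@H]1C
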